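Setting the summer and winter runs hour against hour is a trap. Both substrate-consuming steps proposed are second-order, so at fixed equivalents the rate per unit of substrate scales roughly with the charge. The first-order transfer and dormant steps do not scale that way, so I treated the product of substrate charge and time, which I call the dose, as a hypothesis to test.

| flask | substrate | reagent in the second phase | remark | time | volume of the second phase over the first |
|---|---|---|---|---|---|
| summer | 0.10 M | 0.90 equiv | run made earlier |  |  |
| winter | 0.15 M | 0.90 equiv | run made earlier |  |  |
| midnight | 0.20 M | 1.8 equiv | run made earlier |  |  |
| flask | 0.20 M | 0.900 equiv |  | 3.0 d | 0.25 |

- summer (time / h: target / %): 3.00: 1.4; 8.00: 8.9; 20.0: 19.7; 40.0: 27.5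
- winter (time / h: target / %): 3.00: 3.5; 8.00: 11.4; 20.0: 25.2; 40.0: 32.3
- midnight (time / h: target / %): 5.00: 17.2; 15.0: 42.8; 30.0: 56.8; 40.0: 63.2

(scatter of a reading: 1 percentage point)

- percent here means substrate units held: one self-condensation product counts as two
- in the second phase: reagent in the second phase; everything else is in the first
- charges count per volume of the first phase; a concentration in a rate is the amount of a species over the volume of its own phase; every rate counts per litre of the first phase
- steps that have been proposed: reagent in the reaction phase <-> reagent in the second phase; substrate + reagent in the reaction phase -> target; reagent in the reaction phase <-> dormant form; 2 substrate -> self-condensation product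
- the earlier runs hold the two phases in the same ratio of volumes as the flask asked about

- Sunday's: doubling the transfer coefficient of the reagent in the second phase, all else as stated
- Monday's: doubling the amount of reagent in the second phase, all else as stated

- target at 3.0 d, in percent of the substrate charged
- the change that raises the amount of target at 3.0 d, in percent of the substrate charged most ("none" if none brings more than 2 percentage points) (Sunday's / Monday's / none)
- amount of target at 3.0 d, in percent of the substrate charged, after Monday's

At the dose of its 20.0 h reading, the winter run read 25.2 %; the summer readings, interpolated in the logarithm of dose, gave 24.3 %, with a scatter of 1 percentage point. In the summer run the rate of target fell from 0.00900 /h of the charge between 8.00 h and 20.0 h to 0.00390 /h between 20.0 h and 40.0 h. That is a slowing by a factor of 2.31, while the mean elapsed time grew 2.14-fold. Self-condensation and the dormant form could each contribute, and I did not try to separate them, so I took the total slowing as a rate inverse to dose. Target then rises by a constant amount per e-fold of dose, the log gain, which I read from summer at 20.0 h and winter at 40.0 h as 11 points.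

The flask's dose is 2.40 times winter's last, so I reckoned 42.3 %. Monday's recipe is the midnight charge, which read 63.2 % at 40.0 h, more than my figure for the flask. The forecast gave 43 %, Monday's and 73 %, holding that “more reagent outcompetes dimerisation”.

The flask gave 43.6 %, with Monday's best at 68.6 %.

    reagent in the reaction phase ⇌ reagent in the second phase, rate k1*([reagent in the reaction phase] - [reagent in the second phase]/K1) per volume of the first phase (partition coefficient = 2.60, kL = 0.233 /h)
    substrate + reagent in the reaction phase → target (k = 0.305 /M/h)
    reagent in the reaction phase ⇌ dormant form (K = 2.70, k = 0.0255 /h)
    2 substrate → self-condensation product (k = 0.0706 /M/h)

In this flask, the reagent charge had to reach 0.773 equiv or 1.04 equiv to move the answer by 5 points. For the neighbour with 0.50 M of substrate, at the same equivalents and time, the dose is 6.00 times winter's last, so 11 points gives 52.8 %, and that neighbour flask held 52.8 %.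

The earlier runs and the new flask were generated by integration with made-up constants; noise was put on by code.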